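The earlier runs and the new flask are simulated from invented constants, and the scatter is random.

Gamma holds 3.00 times the E of alpha, yet at the fourth reading it runs 2.83 times as fast as alpha, reckoned by the summed time of step 2, less than in proportion.

| flask | X | G | E | J | time |
|---|---|---|---|---|---|
| alpha | 80.0 mM | 80.0 mM | 2.40 mM |  |  |
| theta | 80.0 mM | 80.0 mM | 2.40 mM | 40.0 mM |  |
| gamma | 80.0 mM | 80.0 mM | 7.20 mM |  |  |
| zeta | 40.0 mM | 80.0 mM | 2.40 mM |  |  |
| beta | 240 mM | 26.0 mM | 2.40 mM |  | 35 min |

- alpha run (time / min: [J] / mM): 1.4: 1.70; 2.2: 2.65; 3.5: 4.49; 5.6: 7.80; 8.8: 12.02; 14: 18.42; 22: 26.68; 35: 37.69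
- theta run (time / min: [J] / mM): 1.4: 41.75; 2.2: 42.80; 3.5: 44.78; 5.6: 48.00; 8.8: 51.99; 14: 58.85; 22: 66.88; 35: 78.13
- gamma run (time / min: [J] / mM): 1.4: 4.56; 2.2: 7.97; 3.5: 13.10; 5.6: 20.18; 8.8: 29.55; 14: 40.90; 22: 53.27; 35: 64.41
- zeta run (time / min: [J] / mM): 1.4: 1.00; 2.2: 2.09; 3.5: 2.99; 5.6: 5.39; 8.8: 8.59; 14: 12.87; 22: 18.40; 35: 24.83

(scatter of a reading: 0.2 mM)

- order of the initial rate in [E], near the charge of the alpha run, the rate being that where two percent of its X are J
- order of the initial rate in [X], near the charge of the alpha run, the rate being that where two percent of its X are J (one fixed amount of J, the same in the runs compared)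
- J in the beta run at 35 min, as a share of the X charged
- which of these the readings show (the substrate is lost by itself / the catalyst dies in pairs / the product decays / the product speeds the reaction / nothing beyond the main steps / an uncatalysed path runs beside)

- Overall: X + G -> J, with E as catalyst.
- Constant volume, constant temperature.
- An order is taken over about fifteen percent of the charge, up and down.

1. The rule, reckoned here, takes E as meeting X and then G, so the two waits add. With X plentiful, G falls pseudo-first-order; with G plentiful, X does. Joining both ends, with E held constant, gives: elapsed time = X time × ln(X charged / X left) + G time × ln(G charged / G left).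

2. In alpha, X and G are equal, so its last reading gives the sum of the two times, 54.9 min. The last zeta reading splits that sum. The X time reads 24.4 min. The G time, the span in which G falls by a factor e under excess X at the E of alpha, reads 30.6 min.

3. Near the alpha charge, the order in X reads as the X time's share of the sum, 0.444. The ratio in the opening sentence reads as an order in E of 0.948.

4. Theta has made 38.13 mM at the last reading and alpha 37.69 mM, so added J shows little effect.

5. Gamma's summed time lengthens from 19.3 min to 21.4 min. That drift is larger than alpha's, so this reckoning reads a catalyst lost faster at higher E, dying in pairs.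

6. In beta, G is the limiting reagent, 26.0 mM against 240 mM of X. At the beta charge, the wait per mM on G is about ten times that on X, so the G time sets the pace in beta. A first pass gives 17.7 mM. The X term then takes 1.87 min from the 35 min, which leaves 17.2 mM of J, or 7.17% of the X charged.

The forecast, on “saturation in both”, gives orders of 0.91 in E and 0.5 in X, 7.1% for beta, and the choice that an uncatalysed path runs beside, where this reckoning gives 0.948, 0.444, 7.17% and the catalyst dying in pairs.

The flask gives 7.10% for beta, orders of 0.92 in E and 0.41 in X, and the catalyst dies in pairs.

    E + X → Vy + Z (22.08 M⁻¹ min⁻¹)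
    Vy + G → J + E (13.32 M⁻¹ min⁻¹)
    2 E → 2 Zo (5.268 M⁻¹ min⁻¹)

The turning of 2 E into 2 Zo moves the readings by 6.3 times the scatter, yet it makes no difference to J in beta at 35 min. For gamma, the X time plus the G time, cut by the ratio of E and taken over one halving, gives 12.7 min, and the J made in gamma came to half of its X charged at 13.3 min.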